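## Retrosynthetic overview

1. Target ⇒ two molecules of chloranthalactone A by head-to-head, anti [2+2] photodimerisation across C8=C9; the cyclobutane is made last.
2. Chloranthalactone A ⇒ a butenolide aldehyde; ring B is closed by an intramolecular vinylogous aldol condensation that creates C8=C9.
3. Methylenebicyclo[3.1.0]hexane ⇒ a 1β-sulfonyloxy-cyclohex-3-ene; cationic C1–C3 closure (homoallyl → cyclopropylcarbinyl, loss of H-15), as a eudesm-3-en-1-yl cation is thought to become a lindenane.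
4. Cyclohexenol ⇒ an acyclic (R,R)-epoxide; epoxide-triggered cation–olefin closure of C5–C10, as germacrene 1(10)-epoxides give 1β-hydroxyeudesmanes.
5. Epoxide ⇒ geranyl bromide + 3-methyltetronic acid (Stille coupling, SeO2 oxidation, Sharpless epoxidation). Ring order: butenolide (bought) → ring A → cyclopropane → ring B → cyclobutane.

Assumption: ring atoms are called by lindenane numbering (C1–C15; C14 is the methyl on C10, C15 the exocyclic methylene carbon), and α/β refer to the usual lindenane drawing with the C10 methyl β.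

## Route

Step 1
Reactants: 1 4-hydroxy-3-methylfuran-2(5H)-one (3-methyltetronic acid)
Product: 2 4-bromo-3-methylfuran-2(5H)-one
Conditions: (COBr)2, DMF (cat.), CH2Cl2, 0 → 25 °C
Reagents that add atoms: oxalyl bromide, BrC(=O)C(=O)Br
Why: Vilsmeier-type activation of the vinylogous acid OH followed by addition–elimination of bromide at C4 (deoxybromination of a tetronic acid); no stereocentre is involved.

Step 2
Reactants: 2 4-bromo-3-methylfuran-2(5H)-one; 3 geranyl bromide [(2E)-1-bromo-3,7-dimethylocta-2,6-diene]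
Product: 5 4-[(2E)-3,7-dimethylocta-2,6-dien-1-yl]-3-methylfuran-2(5H)-one, via butenolidyl stannane 4 (not isolated)
Conditions: (Bu3Sn)2, Pd(PPh3)4 (5 mol %), toluene, 100 °C; then 3, CuI (10 mol %), DMF, 50 °C
Reagents that add atoms: none
Why: Pd-catalysed stannylation of the vinyl bromide, then Stille allyl–alkenyl coupling through a syn-π-allylpalladium that couples at its unsubstituted terminus, so the skipped diene is linear and the 2E geometry of 3 is kept; no stereocentre is formed.

Step 3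
Reactants: 5 4-[(2E)-3,7-dimethylocta-2,6-dien-1-yl]-3-methylfuran-2(5H)-one
Product: 6 4-[(2E,6E)-8-hydroxy-3,7-dimethylocta-2,6-dien-1-yl]-3-methylfuran-2(5H)-one
Conditions: SeO2 (10 mol %), t-BuOOH, salicylic acid (10 mol %), CH2Cl2, 25 °C
Reagents that add atoms: tert-butyl hydroperoxide, CC(C)(C)OO
Why: Sharpless–Umbreit allylic oxidation (ene reaction then [2,3]-shift) attacks the (E)-methyl of the most electron-rich, terminal trisubstituted alkene, which gives the (6E)-allylic alcohol that becomes C9; no stereocentre is formed.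

Step 4
Reactants: 6 4-[(2E,6E)-8-hydroxy-3,7-dimethylocta-2,6-dien-1-yl]-3-methylfuran-2(5H)-one
Product: 8 4-[(2E)-5-[(2R,3R)-3-({[tert-butyl(diphenyl)silyl]oxy}methyl)-3-methyloxiran-2-yl]-3-methylpent-2-en-1-yl]-3-methylfuran-2(5H)-one, via epoxy alcohol 7 (not isolated)
Conditions: Ti(Oi-Pr)4 (10 mol %), D-(−)-diethyl tartrate (12 mol %), t-BuOOH, 4 Å MS, CH2Cl2, −20 °C; then imidazole, TBDPSCl, 0 → 25 °C
Reagents that add atoms: tert-butyl hydroperoxide, CC(C)(C)OO; tert-butyl(chloro)diphenylsilane, CC(C)(C)[Si](Cl)(c1ccccc1)c1ccccc1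
Why: Sharpless–Katsuki asymmetric epoxidation of the (E)-2-methyl allylic alcohol with the D-tartrate sets both epoxide centres as (2R,3R) (C10 and C1) by reagent control, and in situ silylation masks the primary alcohol with a bulky, non-participating group.

Step 5
Reactants: 8 4-[(2E)-5-[(2R,3R)-3-({[tert-butyl(diphenyl)silyl]oxy}methyl)-3-methyloxiran-2-yl]-3-methylpent-2-en-1-yl]-3-methylfuran-2(5H)-one
Product: 9 4-{[(1S,5R,6S)-6-({[tert-butyl(diphenyl)silyl]oxy}methyl)-5-hydroxy-2,6-dimethylcyclohex-2-en-1-yl]methyl}-3-methylfuran-2(5H)-one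
Conditions: BF3·OEt2 (0.3 equiv), CH2Cl2, −78 → −40 °C
Reagents that add atoms: none
Why: Epoxide-initiated cation–olefin cyclisation through a chair-like transition state closes C5–C10 anti to the epoxide oxygen, so C1 keeps its configuration (1β-OH, equatorial), C10 is inverted (methyl axial, β) and the E-alkene places C6 equatorial (H-5 α), after which Zaitsev loss of H-3 from the C4 cation gives the endocyclic alkene.

Step 6
Reactants: 9 4-{[(1S,5R,6S)-6-({[tert-butyl(diphenyl)silyl]oxy}methyl)-5-hydroxy-2,6-dimethylcyclohex-2-en-1-yl]methyl}-3-methylfuran-2(5H)-one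
Product: 11 4-{[(1R,2S,3S,5S)-2-({[tert-butyl(diphenyl)silyl]oxy}methyl)-2-methyl-4-methylidenebicyclo[3.1.0]hexan-3-yl]methyl}-3-methylfuran-2(5H)-one, via cyclohexenyl triflate 10 (not isolated)
Conditions: Tf2O, 2,6-di-tert-butyl-4-methylpyridine, CH2Cl2, −78 → 0 °C
Reagents that add atoms: none
Why: Proposed new method: the equatorial 1β-triflate ionises with backside participation of the C3=C4 π bond (homoallyl → cyclopropylcarbinyl, as in sabinene biosynthesis and the i-steroid rearrangement; closest laboratory analogue is cyclopropane formation from homoallylic triflates), giving the tertiary cyclopropylcarbinyl C4 cation, which loses H-15 to the hindered base to form the exocyclic methylene; inversion at C1 sets C1 and C3 with the cyclopropane CH2 β, syn to the C10 methyl.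

Step 7
Reactants: 11 4-{[(1R,2S,3S,5S)-2-({[tert-butyl(diphenyl)silyl]oxy}methyl)-2-methyl-4-methylidenebicyclo[3.1.0]hexan-3-yl]methyl}-3-methylfuran-2(5H)-one
Product: 12 4-{[(1R,2S,3S,5S)-2-(hydroxymethyl)-2-methyl-4-methylidenebicyclo[3.1.0]hexan-3-yl]methyl}-3-methylfuran-2(5H)-one
Conditions: TBAF, THF, 0 → 25 °C
Reagents that add atoms: none
Why: Fluoride-induced cleavage of the silyl ether (desilylation) under non-acidic conditions that leave the acid-labile methylenecyclopropane and all stereocentres untouched.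

Step 8
Reactants: 12 4-{[(1R,2S,3S,5S)-2-(hydroxymethyl)-2-methyl-4-methylidenebicyclo[3.1.0]hexan-3-yl]methyl}-3-methylfuran-2(5H)-one
Product: 13 (1R,2S,3S,5S)-2-methyl-4-methylidene-3-[(4-methyl-5-oxo-2,5-dihydrofuran-3-yl)methyl]bicyclo[3.1.0]hexane-2-carbaldehyde
Conditions: Dess–Martin periodinane, pyridine, CH2Cl2, 0 → 25 °C
Reagents that add atoms: none
Why: Buffered Dess–Martin oxidation of the neopentyl primary alcohol gives the non-enolisable C9 aldehyde without epimerisable centres or acid exposure.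

Step 9
Reactants: 13 (1R,2S,3S,5S)-2-methyl-4-methylidene-3-[(4-methyl-5-oxo-2,5-dihydrofuran-3-yl)methyl]bicyclo[3.1.0]hexane-2-carbaldehyde
Product: 16 chloranthalactone A, via silyloxyfuran aldehyde 14 (not isolated), via silyl aldol adduct 15 (not isolated)
Conditions: TBSOTf, Et3N, CH2Cl2, −78 → 0 °C; then DBU, 25 °C
Reagents that add atoms: none
Why: One-pot 2-silyloxyfuran formation, intramolecular vinylogous Mukaiyama aldol through the furan γ-carbon C8 (six-membered ring B) and E1cB loss of silanolate give the γ-ylidenebutenolide; C8 and C9 end as sp2 carbons, so the epimer mixture of 15 is of no consequence.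

Step 10
Reactants: 16 chloranthalactone A (two molecules)
Product: 17 chloranthalactone A head-to-head photodimer (target)
Conditions: hν (high-pressure Hg lamp, Pyrex, λ > 300 nm), degassed n-hexane, 25 °C
Reagents that add atoms: none
Why: [2+2] Photocycloaddition of the γ-ylidenebutenolide (the protoanemonin → anemonin mode): C9–C9′ bonding gives the most stabilised 1,4-diradical (two allylic α-oxy C8 radicals), hence head-to-head closure; each half reacts on its α face, anti to the C10 methyl, and the halves lie anti, which sets C8, C9, C8′ and C9′ as in the C2-symmetric target.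

## Compound list

1 | 4-hydroxy-3-methylfuran-2(5H)-one (3-methyltetronic acid) | CC1=C(O)COC1=O | starting material
2 | 4-bromo-3-methylfuran-2(5H)-one | CC1=C(Br)COC1=O | intermediate
3 | geranyl bromide, (2E)-1-bromo-3,7-dimethylocta-2,6-diene | CC(C)=CCC/C(C)=C/CBr | starting material
4 | 3-methyl-4-(tributylstannyl)furan-2(5H)-one | CCCC[Sn](CCCC)(CCCC)C1=C(C)C(=O)OC1 | intermediate
5 | 4-[(2E)-3,7-dimethylocta-2,6-dien-1-yl]-3-methylfuran-2(5H)-one | CC(C)=CCC/C(C)=C/CC1=C(C)C(=O)OC1 | intermediate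
6 | 4-[(2E,6E)-8-hydroxy-3,7-dimethylocta-2,6-dien-1-yl]-3-methylfuran-2(5H)-one | OC/C(C)=C/CC/C(C)=C/CC1=C(C)C(=O)OC1 | intermediate
7 | 4-[(2E)-5-[(2R,3R)-3-(hydroxymethyl)-3-methyloxiran-2-yl]-3-methylpent-2-en-1-yl]-3-methylfuran-2(5H)-one | OC[C@@]1(C)O[C@@H]1CC/C(C)=C/CC1=C(C)C(=O)OC1 | intermediate
8 | 4-[(2E)-5-[(2R,3R)-3-({[tert-butyl(diphenyl)silyl]oxy}methyl)-3-methyloxiran-2-yl]-3-methylpent-2-en-1-yl]-3-methylfuran-2(5H)-one | CC(C)(C)[Si](c1ccccc1)(c1ccccc1)OC[C@@]1(C)O[C@@H]1CC/C(C)=C/CC1=C(C)C(=O)OC1 | intermediate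
9 | 4-{[(1S,5R,6S)-6-({[tert-butyl(diphenyl)silyl]oxy}methyl)-5-hydroxy-2,6-dimethylcyclohex-2-en-1-yl]methyl}-3-methylfuran-2(5H)-one (1β-OH, 10β-Me, 5α-H) | O[C@@H]1CC=C(C)[C@H](CC2=C(C)C(=O)OC2)[C@@]1(C)CO[Si](c1ccccc1)(c1ccccc1)C(C)(C)C | intermediate
10 | (1R,5S,6S)-6-({[tert-butyl(diphenyl)silyl]oxy}methyl)-4,6-dimethyl-5-[(4-methyl-5-oxo-2,5-dihydrofuran-3-yl)methyl]cyclohex-3-en-1-yl trifluoromethanesulfonate | O=S(=O)(O[C@@H]1CC=C(C)[C@H](CC2=C(C)C(=O)OC2)[C@@]1(C)CO[Si](c1ccccc1)(c1ccccc1)C(C)(C)C)C(F)(F)F | intermediate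
11 | 4-{[(1R,2S,3S,5S)-2-({[tert-butyl(diphenyl)silyl]oxy}methyl)-2-methyl-4-methylidenebicyclo[3.1.0]hexan-3-yl]methyl}-3-methylfuran-2(5H)-one | C=C1[C@H]2C[C@H]2[C@](C)(CO[Si](c2ccccc2)(c2ccccc2)C(C)(C)C)[C@H]1CC1=C(C)C(=O)OC1 | intermediate
12 | 4-{[(1R,2S,3S,5S)-2-(hydroxymethyl)-2-methyl-4-methylidenebicyclo[3.1.0]hexan-3-yl]methyl}-3-methylfuran-2(5H)-one | C=C1[C@H]2C[C@H]2[C@](C)(CO)[C@H]1CC1=C(C)C(=O)OC1 | intermediate
13 | (1R,2S,3S,5S)-2-methyl-4-methylidene-3-[(4-methyl-5-oxo-2,5-dihydrofuran-3-yl)methyl]bicyclo[3.1.0]hexane-2-carbaldehyde | C=C1[C@H]2C[C@H]2[C@](C)(C=O)[C@H]1CC1=C(C)C(=O)OC1 | intermediate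
14 | (1R,2S,3S,5S)-3-[(5-{[tert-butyl(dimethyl)silyl]oxy}-4-methylfuran-3-yl)methyl]-2-methyl-4-methylidenebicyclo[3.1.0]hexane-2-carbaldehyde | C=C1[C@H]2C[C@H]2[C@](C)(C=O)[C@H]1Cc1coc(O[Si](C)(C)C(C)(C)C)c1C | intermediate
15 | 9-{[tert-butyl(dimethyl)silyl]oxy}-8,9-dihydrochloranthalactone A (lindenane numbering; mixture of C8/C9 epimers) | C=C1[C@H]2C[C@H]2[C@@]3(C)[C@H]1CC1=C(C)C(=O)OC1C3O[Si](C)(C)C(C)(C)C | intermediate
16 | chloranthalactone A, (4aS,5aS,6aR,6bS)-3,6b-dimethyl-5-methylidene-4,4a,5,5a,6,6a-hexahydrocyclopropa[2,3]indeno[5,6-b]furan-2(6bH)-one (lindenane 1R,3S,5S,10S) | C=C1[C@H]2C[C@H]2[C@@]3(C)[C@H]1CC1=C(C)C(=O)OC1=C3 | intermediate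
17 | chloranthalactone A head-to-head photodimer: C2-symmetric cyclobutane C8–C9–C9′–C8′, both new bonds α on each half, lactone O and H-9 β, halves anti | C=C1[C@H]2C[C@H]2[C@@]2(C)[C@H]1CC1=C(C)C(=O)O[C@]13[C@H]2[C@H]1[C@@]2(C)[C@@H]4C[C@@H]4C(=C)[C@@H]2CC2=C(C)C(=O)O[C@@]213 | target

## Step count and risks

Total step count: 10. Longest linear sequence: 10 (steps 1–10; geranyl bromide 3 enters at step 2).

The three steps most likely to fail:

**Step 6 (cationic cyclopropane closure).** This step has no direct precedent on such a substrate. The triflate 10 can instead undergo a 1,2-shift of the C5–C10 bond (ring contraction to a tertiary cation), simple elimination, or capture of the C4 cation by the silyl ether oxygen. The fallback replaces the cationic closure by an anionic 1,3-displacement; it sets out from 8 and comes back to the route at 11. Epoxide 8 is opened with Cp2TiCl (from Cp2TiCl2 and Mn, THF) in a radical cyclisation that ends only in the exocyclic alkene, 4-{[(1S,2S,3R)-2-({[tert-butyl(diphenyl)silyl]oxy}methyl)-3-hydroxy-2-methyl-6-methylidenecyclohexyl]methyl}-3-methylfuran-2(5H)-one F1. MsCl and Et3N convert it into the 1β-mesylate F2. Ozonolysis (O3, CH2Cl2/MeOH, −78 °C, then Me2S) of the exocyclic methylene, with the electron-poor butenolide alkene left alone, gives the 4-keto mesylate F3. KOt-Bu (THF, −40 °C) forms the C3 enolate, which displaces the mesylate with inversion (3-exo-tet) to give the bicyclo[3.1.0]hexan-2-one F4. Wittig methylenation (Ph3P=CH2, THF) then gives 11.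

**Step 5 (regiochemistry of proton loss after ring closure).** The C4 cation can also give the exocyclic or the tetrasubstituted alkene, or be trapped by the C1 oxygen as a bridged ether; only the Δ3 isomer 9 can enter step 6. The fallback sets out from 8 and comes back at 9. The ring is closed by the Ti(III) radical epoxide opening (Cp2TiCl, THF), which gives the exocyclic alkene alcohol F1 regiospecifically. A cobalt-hydride hydrogen-atom-transfer isomerisation (Co(salen)Cl cat., PhSiH3, benzene, 25 °C) then moves the alkene one position into the ring, giving 9 under neutral conditions.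

**Step 3 (allylic oxidation).** The skipped diene 5 offers other allylic sites (C3, C6, the butenolide CH2), and over-oxidation to the enal is possible. The fallback does the oxidation before the coupling, on a substrate where its selectivity is established; it sets out from 2 and comes back at 6. Commercial geranyl acetate (CC(C)=CCC/C(C)=C/COC(C)=O) is oxidised with SeO2/t-BuOOH to (2E,6E)-8-hydroxy-3,7-dimethylocta-2,6-dien-1-yl acetate F5. Bromide 2 is stannylated as in step 2 to stannane 4. Stannane 4 is then coupled with the allylic acetate terminus of F5 (Pd2(dba)3, LiCl, DMF, 40 °C), the free hydroxyl being tolerated, to give 6.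

Further compounds
F1 | step 6 | 4-{[(1S,2S,3R)-2-({[tert-butyl(diphenyl)silyl]oxy}methyl)-3-hydroxy-2-methyl-6-methylidenecyclohexyl]methyl}-3-methylfuran-2(5H)-one | O[C@@H]1CCC(=C)[C@H](CC2=C(C)C(=O)OC2)[C@@]1(C)CO[Si](c1ccccc1)(c1ccccc1)C(C)(C)C
F2 | step 6 | (1R,2S,3S)-2-({[tert-butyl(diphenyl)silyl]oxy}methyl)-2-methyl-3-[(4-methyl-5-oxo-2,5-dihydrofuran-3-yl)methyl]-4-methylidenecyclohexyl methanesulfonate | CS(=O)(=O)O[C@@H]1CCC(=C)[C@H](CC2=C(C)C(=O)OC2)[C@@]1(C)CO[Si](c1ccccc1)(c1ccccc1)C(C)(C)C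
F3 | step 6 | (1R,2S,3R)-2-({[tert-butyl(diphenyl)silyl]oxy}methyl)-2-methyl-3-[(4-methyl-5-oxo-2,5-dihydrofuran-3-yl)methyl]-4-oxocyclohexyl methanesulfonate | CS(=O)(=O)O[C@@H]1CCC(=O)[C@H](CC2=C(C)C(=O)OC2)[C@@]1(C)CO[Si](c1ccccc1)(c1ccccc1)C(C)(C)C
F4 | step 6 | (1S,3R,4S,5R)-4-({[tert-butyl(diphenyl)silyl]oxy}methyl)-4-methyl-3-[(4-methyl-5-oxo-2,5-dihydrofuran-3-yl)methyl]bicyclo[3.1.0]hexan-2-one | O=C1[C@H]2C[C@H]2[C@](C)(CO[Si](c2ccccc2)(c2ccccc2)C(C)(C)C)[C@H]1CC1=C(C)C(=O)OC1
F0 | step 5 | none | none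
F5 | step 3 | (2E,6E)-8-hydroxy-3,7-dimethylocta-2,6-dien-1-yl acetate | OC/C(C)=C/CC/C(C)=C/COC(C)=O
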